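The data were generated by integration with made-up constants.

You charge 0.80 M of each mirror-image substrate, 1.20 equiv of partner and 2.5 mol% of precatalyst.

in all of them: precatalyst 2.5 mol%

| flask | left-handed substrate | right-handed substrate | partner | remark |
|---|---|---|---|---|
| teal | 0.40 M | 0.40 M | 1.2 equiv | run made earlier |
| green | 0.60 M | 0.60 M | 1.2 equiv | run made earlier |
| flask | 0.80 M | 0.80 M | 1.20 equiv |  |

- teal (time / min: left-handed product / %, left-handed substrate / %): 1.33: 0, 48; 4.00: 11, 39; 6.00: 17, 30; 10.0: 30, 21; 15.0: 34, 16; 20.0: 38, 11
- green (time / min: left-handed product / %, left-handed substrate / %): 1.33: 3, 46; 4.00: 23, 28; 6.00: 29, 20; 10.0: 35, 11; 15.0: 39, 11; 20.0: 39, 11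

(readings scatter by 2 percentage points)

- free catalyst is single-handed; left-handed substrate and right-handed substrate are mirror images of each other, charged as a racemate, each of them at the stated concentration

- factor on the rate of making left-handed product when 5.0 % of the left-handed substrate and right-handed substrate together are converted if precatalyst is charged twice over
- factor on the rate when 5.0 % of the left-handed substrate and right-handed substrate together are converted if precatalyst is charged at 12 mol% instead

The earlier runs start with an induction period. In the green run, time grows 3.01-fold from 1.33 min to 4.00 min, while left-handed product reads 3 % and then 23 %, a factor of 7.67. So product grows faster than time, and the reading lies near time squared.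

I assume the precatalyst left stays close to its charge up to 5.0 % conversion, so it releases free catalyst steadily. Then the catalyst released, bound forms counted, goes as loading times time, and product as loading times time squared. At a fixed conversion, with the substrate and partner charges held, time therefore goes as the inverse root of the loading, and the rate goes as its root. I call this power the loading order at fixed conversion, 0.500. For the doubled charge in this flask, I reckon a factor of 1.41.

The forecast differs. Of the orders in precatalyst and partner it says “The likeliest split is first order in each”, and it gives 2.2 for the doubled charge and 5.5 at 12 mol%.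

The flask gives 1.42 for the doubled charge.

    free catalyst + left-handed substrate ⇌ catalyst intermediate A (K = 3.40 M⁻¹, k = 69.0 M⁻¹ s⁻¹)
    free catalyst + right-handed substrate ⇌ catalyst intermediate B (K = 2.60 M⁻¹, k = 6.80 M⁻¹ s⁻¹)
    partner + catalyst intermediate A → free catalyst + left-handed product (k = 2.20 M⁻¹ s⁻¹)
    partner + catalyst intermediate B → free catalyst + right-handed product (k = 1.00 M⁻¹ s⁻¹)
    partner + precatalyst → free catalyst + spent reagent (k = 0.00220 M⁻¹ s⁻¹)

This flask reaches 5.0 % conversion at 0.926 min. At 3.00 min it holds 74.1 % of its catalyst as precatalyst, 9.52 % as catalyst intermediate A, 9.77 % as catalyst intermediate B and 6.62 % as free catalyst. Going to 12 mol% multiplies the loading by 4.80. Raised to the loading order 0.500, that factor gives 2.19, and the flask gives 2.21.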